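**Retrosynthetic overview**

1. The C7 acetate is β to the ring ketone C9, so the target is the O-acetate of an anti aldol. The C7–C8 bond is cut into the C8 enolate of (S)-2-chloro-4-[(Z)-oct-2-enyl]-4-(trimethylsilyloxy)cyclopent-2-enone and methyl (Z)-7-oxohept-5-enoate; this union sets C7 and C8 together and leaves only O-acetylation and O-desilylation.
2. Enabling feature: in the cyclopentenone ring the C9 carbonyl has one enolisable neighbour, C8H2 (C10 is the sp2 C–Cl carbon, C12 a quaternary carbinol carbon). Only one ring-locked E(O) enolate can form, and the quaternary C12 (small OSiMe3 on one face, octenyl CH2 on the other) differentiates its faces.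
3. Donor: (R)-4-silyloxycyclopentenone; α-selective (Z)-octenylbarium 1,2-addition anti to the silyloxy group sets C12, desilylation/oxidation transposes the enone, and epoxidation, chloride opening and mesylate E1cB elimination install C10–Cl.
4. Acceptor: hex-5-ynoic acid; hydroxymethylation, esterification, Lindlar reduction, Dess–Martin oxidation.
5. Ring order: no ring is formed; the cyclopentenone ring is carried through from the chiral-pool enone.

Key step: step 12

Remark: prostanoid numbering is used in the text (C1 = ester carbon, C8–C12 = ring, C13–C20 = octenyl chain); by CIP analysis of the given structure the target is 7S,8R,12S.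
Assumption: compounds 1, 3 and 13 are taken as commercial, and the minor diastereomer of step 2 is removed by chromatography before step 4, because C4 of 3 is the only source of absolute configuration.

**Route**

Step 1
Reactants: 1 (Z)-oct-2-en-1-ol
Product: 2 (Z)-1-chlorooct-2-ene
Conditions: NCS, Me2S, CH2Cl2, −20 → 0 °C
Reagents that add atoms: N-chlorosuccinimide, O=C1CCC(=O)N1Cl
Why: Corey–Kim chlorination: the alkoxysulfonium ion formed from NCS/Me2S is displaced by chloride in an SN2 reaction at the primary allylic carbon, so neither allylic transposition nor loss of the Z geometry is expected.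

Step 2
Reactants: 2 (Z)-1-chlorooct-2-ene; 3 (R)-4-(tert-butyldimethylsilyloxy)cyclopent-2-en-1-one
Product: 5 (1S,4R)-4-(tert-butyldimethylsilyloxy)-1-[(2Z)-oct-2-en-1-yl]cyclopent-2-en-1-ol, via (Z)-oct-2-enylbarium chloride 4 (not isolated)
Conditions: activated Ba (BaI2 + 2 Li biphenylide, THF, rt); 2, −78 °C; then 3, −78 °C; H2O quench
Reagents that add atoms: none
Why: α-Selective allylbarium addition (a Grignard-type 1,2-addition): allylbarium reagents generated at −78 °C keep their double-bond geometry and react with ketones and enones at the unsubstituted α-carbon in a 1,2-sense, and the new tertiary carbinol centre is set by attack on the carbonyl face anti to the C4 silyloxy group, which puts the octenyl chain trans and the hydroxyl cis to OTBS.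

Step 3
Reactants: 5 (1S,4R)-4-(tert-butyldimethylsilyloxy)-1-[(2Z)-oct-2-en-1-yl]cyclopent-2-en-1-ol
Product: 6 (1S,4R)-1-[(2Z)-oct-2-en-1-yl]cyclopent-2-ene-1,4-diol
Conditions: TBAF, THF, 0 °C → rt
Reagents that add atoms: none
Why: Fluoride-induced desilylation driven by the Si–F bond removes the secondary TBS ether without touching the tertiary allylic alcohol or either alkene.

Step 4
Reactants: 6 (1S,4R)-1-[(2Z)-oct-2-en-1-yl]cyclopent-2-ene-1,4-diol
Product: 7 (S)-4-hydroxy-4-[(2Z)-oct-2-en-1-yl]cyclopent-2-en-1-one
Conditions: activated MnO2, CH2Cl2, rt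
Reagents that add atoms: none
Why: Chemoselective MnO2 oxidation of the secondary allylic alcohol (the tertiary alcohol cannot be oxidised) transposes the enone and erases the silyloxy-bearing stereocentre after it has relayed its configuration to the quaternary carbinol carbon.

Step 5
Reactants: 7 (S)-4-hydroxy-4-[(2Z)-oct-2-en-1-yl]cyclopent-2-en-1-one
Product: 8 (4S)-2,3-epoxy-4-hydroxy-4-[(2Z)-oct-2-en-1-yl]cyclopentan-1-one (epoxide on the hydroxyl face)
Conditions: 30% H2O2, NaOH (cat.), MeOH, 0 °C
Reagents that add atoms: hydrogen peroxide, OO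
Why: Weitz–Scheffer nucleophilic epoxidation: hydroperoxide adds only to the electron-poor enone and not to the isolated Z-alkene, and the epoxide configuration (expected on the hydroxyl face, anti to the octenyl CH2) is of no consequence because both epoxide carbons become sp2 again in step 6.

Step 6
Reactants: 8 (4S)-2,3-epoxy-4-hydroxy-4-[(2Z)-oct-2-en-1-yl]cyclopentan-1-one
Product: 11 (S)-2-chloro-4-hydroxy-4-[(2Z)-oct-2-en-1-yl]cyclopent-2-en-1-one, via chlorohydrin 9 (not isolated), via mesylate 10 (not isolated)
Conditions: LiCl, AcOH, THF, rt; then MsCl, Et3N, CH2Cl2, 0 °C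
Reagents that add atoms: lithium chloride, [Li+].[Cl-]
Why: Chloride opening of an α,β-epoxy ketone under buffered LiCl/AcOH conditions occurs by SN2 attack at the carbonyl-activated α-carbon (the β-carbon is neopentyl) to give the trans α-chloro-β-hydroxy ketone, whose secondary hydroxyl is then mesylated selectively and expelled by E1cB elimination through the chlorine-acidified α-CH, whereas the tertiary hydroxyl is neither sulfonylated nor a competent leaving group under these non-acidic conditions.

Step 7
Reactants: 11 (S)-2-chloro-4-hydroxy-4-[(2Z)-oct-2-en-1-yl]cyclopent-2-en-1-one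
Product: 12 (S)-2-chloro-4-[(2Z)-oct-2-en-1-yl]-4-(trimethylsilyloxy)cyclopent-2-en-1-one
Conditions: N-(trimethylsilyl)imidazole, CH2Cl2, rt
Reagents that add atoms: N-(trimethylsilyl)imidazole, C[Si](C)(C)n1ccnc1
Why: Silylation of the tertiary alcohol with a neutral, powerful silyl donor; trimethylsilyl is chosen because it blocks β-alkoxide chemistry in the aldol while remaining the smallest possible group on the oxygen-bearing face of the quaternary carbon.

Step 8
Reactants: 13 hex-5-ynoic acid
Product: 15 7-hydroxyhept-5-ynoic acid, via dilithium dianion 14 (not isolated)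
Conditions: n-BuLi (2.2 equiv), THF, −78 → 0 °C; (CH2O)n; 1 M HCl work-up
Reagents that add atoms: paraformaldehyde (as formaldehyde), C=O
Why: Hydroxymethylation of a lithium acetylide: two equivalents of base give the carboxylate–acetylide dianion, in which only the acetylide carbon is nucleophilic towards formaldehyde.

Step 9
Reactants: 15 7-hydroxyhept-5-ynoic acid
Product: 16 methyl 7-hydroxyhept-5-ynoate
Conditions: MeOH, H2SO4 (cat.), rt
Reagents that add atoms: methanol, CO
Why: Fischer esterification in excess methanol converts the acid into the methyl ester without affecting the propargylic alcohol or the alkyne.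

Step 10
Reactants: 16 methyl 7-hydroxyhept-5-ynoate
Product: 17 methyl (5Z)-7-hydroxyhept-5-enoate
Conditions: H2 (1 atm), Lindlar catalyst, quinoline, EtOAc, rt
Reagents that add atoms: none
Why: Lindlar semihydrogenation delivers H2 syn to the alkyne on the poisoned palladium surface and stops at the alkene, which sets the 5Z geometry.

Step 11
Reactants: 17 methyl (5Z)-7-hydroxyhept-5-enoate
Product: 18 methyl (5Z)-7-oxohept-5-enoate
Conditions: Dess–Martin periodinane, pyridine, CH2Cl2, 0 °C
Reagents that add atoms: none
Why: Dess–Martin oxidation under pyridine-buffered, non-enolising conditions gives the Z-enal without Z to E isomerisation, provided the aldehyde is used at once in step 12.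

Step 12
Reactants: 12 (S)-2-chloro-4-[(2Z)-oct-2-en-1-yl]-4-(trimethylsilyloxy)cyclopent-2-en-1-one; 18 methyl (5Z)-7-oxohept-5-enoate
Product: 21 methyl (5Z,7S)-7-[(1R,2S)-4-chloro-2-[(2Z)-oct-2-en-1-yl]-5-oxo-2-(trimethylsilyloxy)cyclopent-3-en-1-yl]-7-hydroxyhept-5-enoate, via boron dienolate 19 (not isolated), via boron aldolate 20 (not isolated)
Conditions: (c-Hex)2BCl, Et3N, Et2O, −78 → 0 °C; then 18, −78 → −20 °C; pH 7 buffer/MeOH (non-oxidative work-up)
Reagents that add atoms: none
Why: Soft enolisation with (c-Hex)2BCl/Et3N can only remove a proton from C8 (C10 is the chlorinated sp2 carbon and C12 is quaternary), giving the ring-locked E(O) dicyclohexylboron dienolate 19, which adds to the aldehyde through a closed six-membered chair (Zimmerman–Traxler) transition state to give boron aldolate 20, hydrolysed on work-up. The closest known reaction type is the anti-selective dicyclohexylboron aldol reaction of cyclic ketones, and aldol reactions of α'-enolates of 4-silyloxycyclopent-2-enones with aldehydes are the matching substrate class. No ring of the product is closed in this step; the only ring involved is the transient boron-containing chair. C8 is controlled by the quaternary C12: the aldehyde approaches the enolate face that carries the small OSiMe3 group, anti to the octenyl CH2 and antiperiplanar to the better σ-donating C12–C13 bond, so the new side chain ends up trans to the octenyl chain. C7 is controlled by the chair: with the E(O) enolate and the alkenyl group of 18 equatorial the anti aldol results, which together with the facial choice is the 7S,8R arrangement of the target. The step needs regioselective enolisation (secured by the absence of any other enolisable C–H), 1,2-addition to the enal with retention of the Z geometry (secured by the closed boron transition state at −78 °C and a neutral work-up that also spares the chloroenone) and no β-elimination of the silyloxy group (covalent boron enolate at low temperature).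

Step 13
Reactants: 21 methyl (5Z,7S)-7-[(1R,2S)-4-chloro-2-[(2Z)-oct-2-en-1-yl]-5-oxo-2-(trimethylsilyloxy)cyclopent-3-en-1-yl]-7-hydroxyhept-5-enoate
Product: 23 punaglandin 8, methyl (5Z,7S)-7-acetoxy-7-[(1R,2S)-4-chloro-2-hydroxy-2-[(2Z)-oct-2-en-1-yl]-5-oxocyclopent-3-en-1-yl]hept-5-enoate, via 12-O-trimethylsilyl acetate 22 (not isolated)
Conditions: Ac2O, pyridine, CH2Cl2, 0 °C; then AcOH/THF/H2O (3:1:1), rt
Reagents that add atoms: acetic anhydride, CC(=O)OC(C)=O
Why: Acylation of the secondary allylic alcohol with acetic anhydride in pyridine without DMAP at 0 °C avoids E1cB loss of the new β-acetoxy group, and mild aqueous acetic acid then hydrolyses only the labile tertiary trimethylsilyl ether, leaving the acetate, the methyl ester, the chloroenone and both Z-alkenes intact and no stereocentre touched.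

**Compound list**

1 | (Z)-oct-2-en-1-ol | CCCCC/C=C\CO | starting material
2 | (Z)-1-chlorooct-2-ene | CCCCC/C=C\CCl | intermediate
3 | (R)-4-(tert-butyldimethylsilyloxy)cyclopent-2-en-1-one | O=C1C=C[C@H](O[Si](C)(C)C(C)(C)C)C1 | starting material
4 | (Z)-oct-2-enylbarium chloride | CCCCC/C=C\C[Ba]Cl | intermediate
5 | (1S,4R)-4-(tert-butyldimethylsilyloxy)-1-[(2Z)-oct-2-en-1-yl]cyclopent-2-en-1-ol (OH cis to OTBS) | CCCCC/C=C\C[C@@]1(O)C=C[C@H](O[Si](C)(C)C(C)(C)C)C1 | intermediate
6 | (1S,4R)-1-[(2Z)-oct-2-en-1-yl]cyclopent-2-ene-1,4-diol (cis-diol) | CCCCC/C=C\C[C@@]1(O)C=C[C@H](O)C1 | intermediate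
7 | (S)-4-hydroxy-4-[(2Z)-oct-2-en-1-yl]cyclopent-2-en-1-one | CCCCC/C=C\C[C@@]1(O)C=CC(=O)C1 | intermediate
8 | (4S)-2,3-epoxy-4-hydroxy-4-[(2Z)-oct-2-en-1-yl]cyclopentan-1-one, epoxide cis to the hydroxyl | CCCCC/C=C\C[C@@]1(O)[C@@H]2O[C@@H]2C(=O)C1 | intermediate
9 | (4S)-2-chloro-3,4-dihydroxy-4-[(2Z)-oct-2-en-1-yl]cyclopentan-1-one, Cl trans to 3-OH, 3-OH cis to 4-OH | CCCCC/C=C\C[C@@]1(O)[C@H](O)[C@@H](Cl)C(=O)C1 | intermediate
10 | 3-O-methanesulfonate of 9 | CCCCC/C=C\C[C@@]1(O)[C@H](OS(C)(=O)=O)[C@@H](Cl)C(=O)C1 | intermediate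
11 | (S)-2-chloro-4-hydroxy-4-[(2Z)-oct-2-en-1-yl]cyclopent-2-en-1-one | CCCCC/C=C\C[C@@]1(O)C=C(Cl)C(=O)C1 | intermediate
12 | (S)-2-chloro-4-[(2Z)-oct-2-en-1-yl]-4-(trimethylsilyloxy)cyclopent-2-en-1-one | CCCCC/C=C\C[C@@]1(O[Si](C)(C)C)C=C(Cl)C(=O)C1 | intermediate
13 | hex-5-ynoic acid | C#CCCCC(=O)O | starting material
14 | lithium 6-lithiohex-5-ynoate (dianion) | [Li]C#CCCCC(=O)O[Li] | intermediate
15 | 7-hydroxyhept-5-ynoic acid | OCC#CCCCC(=O)O | intermediate
16 | methyl 7-hydroxyhept-5-ynoate | COC(=O)CCCC#CCO | intermediate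
17 | methyl (5Z)-7-hydroxyhept-5-enoate | COC(=O)CCC/C=C\CO | intermediate
18 | methyl (5Z)-7-oxohept-5-enoate | COC(=O)CCC/C=C\C=O | intermediate
19 | dicyclohexylboron dienolate of 12 (2-boryloxy-3-chloro-5-octenyl-5-silyloxycyclopenta-1,3-diene, S at the quaternary carbon) | CCCCC/C=C\C[C@@]1(O[Si](C)(C)C)C=C(Cl)C(OB(C2CCCCC2)C2CCCCC2)=C1 | intermediate
20 | 7-O-dicyclohexylboryl aldolate of 21 | CCCCC/C=C\C[C@@]1(O[Si](C)(C)C)C=C(Cl)C(=O)[C@@H]1[C@H](/C=C\CCCC(=O)OC)OB(C2CCCCC2)C2CCCCC2 | intermediate
21 | methyl (5Z,7S)-7-[(1R,2S)-4-chloro-2-[(2Z)-oct-2-en-1-yl]-5-oxo-2-(trimethylsilyloxy)cyclopent-3-en-1-yl]-7-hydroxyhept-5-enoate | CCCCC/C=C\C[C@@]1(O[Si](C)(C)C)C=C(Cl)C(=O)[C@@H]1[C@H](/C=C\CCCC(=O)OC)O | intermediate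
22 | methyl (5Z,7S)-7-acetoxy-7-[(1R,2S)-4-chloro-2-[(2Z)-oct-2-en-1-yl]-5-oxo-2-(trimethylsilyloxy)cyclopent-3-en-1-yl]hept-5-enoate | CCCCC/C=C\C[C@@]1(O[Si](C)(C)C)C=C(Cl)C(=O)[C@@H]1[C@H](/C=C\CCCC(=O)OC)OC(C)=O | intermediate
23 | punaglandin 8, methyl (5Z,7S)-7-acetoxy-7-[(1R,2S)-4-chloro-2-hydroxy-2-[(2Z)-oct-2-en-1-yl]-5-oxocyclopent-3-en-1-yl]hept-5-enoate | CCCCC/C=C\C[C@@]1(O)C=C(Cl)C(=O)[C@@H]1[C@H](/C=C\CCCC(=O)OC)OC(C)=O | target

**Step count**

Total steps: 13 (7 to donor 12, 4 to acceptor 18, 2 after the union).
Longest linear sequence: 9 steps (steps 1, 2, 3, 4, 5, 6, 7, 12, 13).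

**Steps most likely to fail**

Step 12. The process at risk is simple diastereoselection at C7: in the chair the alkenyl group lies gauche to the quaternary C12, so the syn pathway may compete; β-elimination of the silyloxy group or Z to E isomerisation of the enal are further risks. The fallback no longer sets C7 in the C–C bond formation but corrects it afterwards. It sets out from 12 (with 18): the lithium enolate (LDA, THF, −78 °C) is transmetalated with ClTi(OiPr)3, a metal whose enolates give syn aldols irrespective of enolate geometry, which should give the 7-epimeric aldol methyl (5Z,7R)-7-[(1R,2S)-4-chloro-2-[(2Z)-oct-2-en-1-yl]-5-oxo-2-(trimethylsilyloxy)cyclopent-3-en-1-yl]-7-hydroxyhept-5-enoate F1. Mitsunobu esterification of F1 with acetic acid (PPh3, DIAD, THF, 0 °C) installs the acetate with inversion at C7 and comes back to the route at 22, which is desilylated as in step 13.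

Step 2. The process at risk is loss of α-regioselectivity or Z geometry through equilibration of the allylmetal, or enolisation of 3 followed by loss of silyloxide. The fallback builds the octenyl chain by olefination instead of allylation and sets out from 3. The lithium enolate of ethyl acetate (LDA, EtOAc, THF, −78 °C) should add 1,2 anti to the silyloxy group to give ethyl 2-[(1R,4R)-4-(tert-butyldimethylsilyloxy)-1-hydroxycyclopent-2-en-1-yl]acetate F2. Silylation (TESOTf, 2,6-lutidine) gives the triethylsilyl ether of that ester F3, and DIBAL-H at −78 °C gives 2-[4-(tert-butyldimethylsilyloxy)-1-(triethylsilyloxy)cyclopent-2-en-1-yl]acetaldehyde F4. A salt-free Wittig reaction with hexylidenetriphenylphosphorane (n-hexylPPh3Br, NaHMDS, THF, −78 °C) gives the Z-alkene, the 1-O-triethylsilyl ether of 5 F5, and TBAF removes both silyl groups to come back to the route at 6.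

Step 6. The process at risk is chloride opening at the wrong epoxide carbon, or dehydration or retro-aldol cleavage of the tertiary β-hydroxy ketone while C10–C11 is saturated. The fallback introduces the halogen by a nucleophile-catalysed α-halogenation that leaves the isolated Z-alkene alone, and sets out from 7. Pyridine-catalysed α-iodination (I2, pyridine, CH2Cl2; conjugate addition, iodination, elimination) should give (S)-4-hydroxy-2-iodo-4-[(2Z)-oct-2-en-1-yl]cyclopent-2-en-1-one F6, and copper(I) chloride-mediated halogen exchange (CuCl, DMF, 60–80 °C) comes back to the route at 11.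

**Further compounds**

F1 | step 12 | methyl (5Z,7R)-7-[(1R,2S)-4-chloro-2-[(2Z)-oct-2-en-1-yl]-5-oxo-2-(trimethylsilyloxy)cyclopent-3-en-1-yl]-7-hydroxyhept-5-enoate | CCCCC/C=C\C[C@@]1(O[Si](C)(C)C)C=C(Cl)C(=O)[C@@H]1[C@@H](/C=C\CCCC(=O)OC)O
F2 | step 2 | ethyl 2-[(1R,4R)-4-(tert-butyldimethylsilyloxy)-1-hydroxycyclopent-2-en-1-yl]acetate (side chain trans to OTBS) | CCOC(=O)C[C@@]1(O)C=C[C@H](O[Si](C)(C)C(C)(C)C)C1
F3 | step 2 | ethyl 2-[4-(tert-butyldimethylsilyloxy)-1-(triethylsilyloxy)cyclopent-2-en-1-yl]acetate (same configuration as F2) | CCOC(=O)C[C@@]1(O[Si](CC)(CC)CC)C=C[C@H](O[Si](C)(C)C(C)(C)C)C1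
F4 | step 2 | 2-[4-(tert-butyldimethylsilyloxy)-1-(triethylsilyloxy)cyclopent-2-en-1-yl]acetaldehyde (same configuration as F2) | O=CC[C@@]1(O[Si](CC)(CC)CC)C=C[C@H](O[Si](C)(C)C(C)(C)C)C1
F5 | step 2 | 1-O-triethylsilyl ether of 5 | CCCCC/C=C\C[C@@]1(O[Si](CC)(CC)CC)C=C[C@H](O[Si](C)(C)C(C)(C)C)C1
F6 | step 6 | (S)-4-hydroxy-2-iodo-4-[(2Z)-oct-2-en-1-yl]cyclopent-2-en-1-one | CCCCC/C=C\C[C@@]1(O)C=C(I)C(=O)C1
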